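**Retrosynthetic overview**

1. Crassocolide B ⇐ (C3 acetylation, C4 desilylation, C3 ketone reduction) ⇐ 14-membered 3-ketone. Its unit C17H2=C15–C1–C2–C3(=O) is a γ,δ-unsaturated ketone, the retron of a Carroll (decarboxylative Claisen) rearrangement.
2. Key disconnection C1–C2: the carbocycle comes from an acyclic tert-butyl β-keto ester that already carries the lactone as a 3-(hydroxymethyl)butenolide. In one operation: acylketene formation, O-acylation of C17–OH (temporary 18-membered lactone), [3,3] ring contraction, loss of CO2. The same event sets C1 and unveils the exocyclic methylene.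
3. Enabling feature: the butenolide alkene C15=C1 with its exocyclic C17–O is an allylic alcohol whose γ-carbon is C1, and C2 sits between the C3 ketone and an ester carbon that is lost. No radical, cation or organometal is placed at C2/C3, so the C7=C8 alkene six atoms away cannot cyclize onto it.
4. Acyclic precursor ⇐ vinylogous Mukaiyama aldol (C13–C14 bond, sets C13 and C14) of a farnesol-derived enal (C2–C13; C4 from Sharpless epoxidation, C13 by SeO2 oxidation) with a 2-silyloxyfuran made from 3-furanmethanol.
5. Ring order: five-membered lactone first (present as furanone/silyloxyfuran before the fragments are joined), temporary 18-membered lactone second, 14-membered carbocycle last.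

Key step: step 14

Remark on numbering: cembrane numbering is used for the skeleton (C1 = ring-fusion CH, the lactone β-carbon; C2–C13 = chain; C14 = lactone O–CH; C15 = α-carbon; C16 = C=O; C17 = exocyclic CH2). In the acyclic esters, IUPAC locants 2–13 coincide with C2–C13, and locant 1 is the ester carbon that is later lost as CO2.

Assumption: the sense of induction of the chromium–salen catalyst in step 11 is taken to be the required one with the (R,R)-ligand; if it is the opposite, the (S,S)-ligand is used.

**Step 1**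
Reactants: 1 (2E,6E)-farnesol
Product: 2 (2R,3R,6E)-2,3-epoxy-3,7,11-trimethyldodeca-6,10-dien-1-ol
Conditions: Ti(OiPr)4 (10 mol %), D-(−)-diethyl tartrate (12 mol %), t-BuOOH, 4 Å MS, CH2Cl2, −20 °C
Reagents that add atoms: tert-butyl hydroperoxide CC(C)(C)OO
Why: Sharpless asymmetric epoxidation touches only the allylic-alcohol alkene, and the D-(−)-tartrate ligand delivers oxygen to the face that gives the (2R,3R)-epoxide, which fixes the later C4 stereocenter.

**Step 2**
Reactants: 2 (2R,3R,6E)-2,3-epoxy-3,7,11-trimethyldodeca-6,10-dien-1-ol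
Product: 3 (2S,3R,6E)-1-chloro-2,3-epoxy-3,7,11-trimethyldodeca-6,10-diene
Conditions: PPh3, CCl4, NaHCO3, reflux
Reagents that add atoms: carbon tetrachloride ClC(Cl)(Cl)Cl
Why: Appel chlorination of the primary alcohol under neutral conditions should leave the epoxide and both stereocenters untouched (the descriptor at C2 changes only through ligand priority).

**Step 3**
Reactants: 3 (2S,3R,6E)-1-chloro-2,3-epoxy-3,7,11-trimethyldodeca-6,10-diene
Product: 4 (3R,6E)-3,7,11-trimethyldodeca-6,10-dien-1-yn-3-ol
Conditions: n-BuLi (3.5 equiv), THF, −40 → −20 °C; then H2O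
Reagents that add atoms: none
Why: base-induced twofold elimination of a 2,3-epoxy chloride to a terminal propargylic alcohol is a known fragmentation, and the carbinol C–O bond is never broken, so the tertiary stereocenter is retained.

**Step 4**
Reactants: 4 (3R,6E)-3,7,11-trimethyldodeca-6,10-dien-1-yn-3-ol
Product: 5 (3R,6E)-3-(tert-butyldimethylsilyloxy)-3,7,11-trimethyldodeca-6,10-dien-1-yne
Conditions: TBSOTf, 2,6-lutidine, CH2Cl2, 0 °C
Reagents that add atoms: tert-butyldimethylsilyl trifluoromethanesulfonate CC(C)(C)[Si](C)(C)OS(=O)(=O)C(F)(F)F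
Why: silylation with the silyl triflate is the standard way to protect a tertiary alcohol; this group must survive until step 16 so that no tetronic acid can form in the key step.

**Step 5**
Reactants: 5 (3R,6E)-3-(tert-butyldimethylsilyloxy)-3,7,11-trimethyldodeca-6,10-dien-1-yne
Product: 6 tert-butyl (4R,7E)-4-(tert-butyldimethylsilyloxy)-4,8,12-trimethyltrideca-7,11-dien-2-ynoate
Conditions: n-BuLi, THF, −78 °C; Boc2O, −78 → 0 °C; then H2O
Reagents that add atoms: di-tert-butyl dicarbonate CC(C)(C)OC(=O)OC(=O)OC(C)(C)C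
Why: C-acylation of a lithium acetylide with the dicarbonate is a known route to tert-butyl ynoates; the ynoate is a non-acidic, oxidation-stable mask of the β-keto ester.

**Step 6**
Reactants: 6 tert-butyl (4R,7E)-4-(tert-butyldimethylsilyloxy)-4,8,12-trimethyltrideca-7,11-dien-2-ynoate
Product: 7 tert-butyl (4R,7E,11E)-4-(tert-butyldimethylsilyloxy)-13-hydroxy-4,8,12-trimethyltrideca-7,11-dien-2-ynoate
Conditions: SeO2 (0.3 equiv), t-BuOOH, salicylic acid (cat.), CH2Cl2, 0 °C → rt
Reagents that add atoms: tert-butyl hydroperoxide CC(C)(C)OO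
Why: selenium dioxide allylic oxidation (ene reaction then [2,3] shift) is selective for the (E)-methyl group of the terminal trisubstituted alkene and should give the (E)-allylic alcohol at C13.

**Step 7**
Reactants: 7 tert-butyl (4R,7E,11E)-4-(tert-butyldimethylsilyloxy)-13-hydroxy-4,8,12-trimethyltrideca-7,11-dien-2-ynoate
Product: 9 tert-butyl (4R,7E,11E)-4-(tert-butyldimethylsilyloxy)-13-hydroxy-4,8,12-trimethyl-3-oxotrideca-7,11-dienoate, via enamino ester 8 (not isolated)
Conditions: pyrrolidine (1.2 equiv), EtOH, rt; then aqueous oxalic acid, THF, rt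
Reagents that add atoms: water O; pyrrolidine C1CCNC1 (present in 8 only)
Why: conjugate addition of a secondary amine to the ynoate β-carbon followed by enamine hydrolysis is a known net hydration of an ynoate to a β-keto ester, and C4 carries no hydrogen so no allene isomerization can occur.

**Step 8**
Reactants: 9 tert-butyl (4R,7E,11E)-4-(tert-butyldimethylsilyloxy)-13-hydroxy-4,8,12-trimethyl-3-oxotrideca-7,11-dienoate
Product: 10 tert-butyl (4R,7E,11E)-4-(tert-butyldimethylsilyloxy)-4,8,12-trimethyl-3,13-dioxotrideca-7,11-dienoate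
Conditions: MnO2, CH2Cl2, rt
Reagents that add atoms: none
Why: allylic alcohol oxidation with MnO2 is chemoselective and should give the (E)-enal without touching the β-keto ester.

**Step 9**
Reactants: 11 3-furanmethanol
Product: 13 3-(hydroxymethyl)furan-2(5H)-one, via boronate 12 (not isolated)
Conditions: n-BuLi (2.2 equiv), THF, −78 → 0 °C; B(OMe)3, −78 °C → rt; 30% H2O2, aqueous NaHCO3, 0 °C
Reagents that add atoms: hydrogen peroxide OO; trimethyl borate COB(OC)OC (present in 12 only)
Why: alkoxide-directed lithiation at C2 of the furan, borylation and oxidation give the 2-hydroxyfuran, which tautomerizes to the conjugated butenolide (known furan-to-butenolide sequence).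

**Step 10**
Reactants: 13 3-(hydroxymethyl)furan-2(5H)-one
Product: 15 2-(trimethylsilyloxy)-3-[(tert-butyldimethylsilyloxy)methyl]furan, via silyl ether 14 (not isolated)
Conditions: TBSCl, Et3N, 4-(dimethylamino)pyridine (cat.), CH2Cl2, 0 °C; then Et3N, TMSOTf, 0 °C
Reagents that add atoms: tert-butyldimethylsilyl chloride CC(C)(C)[Si](C)(C)Cl; trimethylsilyl trifluoromethanesulfonate C[Si](C)(C)OS(=O)(=O)C(F)(F)F
Why: O-silylation of the primary alcohol followed by soft enolization of the butenolide is the standard preparation of a 2-silyloxyfuran.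

**Step 11**
Reactants: 10 tert-butyl (4R,7E,11E)-4-(tert-butyldimethylsilyloxy)-4,8,12-trimethyl-3,13-dioxotrideca-7,11-dienoate; 15 2-(trimethylsilyloxy)-3-[(tert-butyldimethylsilyloxy)methyl]furan
Product: 16 tert-butyl (4R,7E,11E,13S)-4-(tert-butyldimethylsilyloxy)-13-hydroxy-13-[(2R)-4-[(tert-butyldimethylsilyloxy)methyl]-5-oxo-2,5-dihydrofuran-2-yl]-4,8,12-trimethyl-3-oxotrideca-7,11-dienoate
Conditions: 15 (1.5 equiv), [Cr((R,R)-salen)]SbF6 (5 mol %; salen = N,N′-bis(3,5-di-tert-butylsalicylidene)cyclohexane-1,2-diaminate), i-PrOH (1.2 equiv), CH2Cl2, −20 °C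
Reagents that add atoms: none
Why: catalytic enantioselective vinylogous Mukaiyama aldol reaction in which the cationic trivalent chromium Lewis acid binds the enal and the furan γ-carbon adds 1,2 through an open transition state, so the catalyst sets the aldehyde face (C13, S) and the anti approach sets C14 (R), with C4 too remote to interfere.

**Step 12**
Reactants: 16 (the aldol adduct of step 11)
Product: 17 tert-butyl (4R,7E,11E,13S)-13-acetoxy-4-(tert-butyldimethylsilyloxy)-13-[(2R)-4-[(tert-butyldimethylsilyloxy)methyl]-5-oxo-2,5-dihydrofuran-2-yl]-4,8,12-trimethyl-3-oxotrideca-7,11-dienoate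
Conditions: Ac2O, pyridine, 4-(dimethylamino)pyridine (cat.), CH2Cl2, 0 °C
Reagents that add atoms: acetic anhydride CC(=O)OC(C)=O
Why: acylation of the secondary allylic alcohol under weakly basic conditions installs the C13 acetate of the target early, where it also blocks O13 from trapping the acylketene in step 14.

**Step 13**
Reactants: 17 (the C13 acetate of step 12)
Product: 18 tert-butyl (4R,7E,11E,13S)-13-acetoxy-4-(tert-butyldimethylsilyloxy)-13-[(2R)-4-(hydroxymethyl)-5-oxo-2,5-dihydrofuran-2-yl]-4,8,12-trimethyl-3-oxotrideca-7,11-dienoate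
Conditions: HF·pyridine, pyridine, THF, 0 °C
Reagents that add atoms: none
Why: buffered fluoride desilylation should cleave the primary allylic silyl ether much faster than the tertiary one at C4, and it spares the acetate and the butenolide.

**Step 14**
Reactants: 18 (the seco β-keto ester of step 13)
Product: 22 (1R,4R,7E,11E,13S,14R)-13-acetoxy-4-(tert-butyldimethylsilyloxy)-3-oxocembra-7,11,15(17)-trien-16,14-olide, via acylketene 19 (not isolated), via macrocyclic allyl β-keto ester 20 (not isolated), via β-keto acid 21 (not isolated)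
Conditions: mesitylene, 160 °C, 18 added over 10 h by syringe pump (final 0.5 mM), 2,6-di-tert-butyl-4-methylphenol (cat.), N2 sweep
Reagents that add atoms: none
Why: Proposed new method: thermolysis of the tert-butyl β-keto ester expels tert-butanol to give acylketene 19, which the primary allylic C17 hydroxyl traps to close the temporary 18-membered β-keto lactone 20; the enol of 20 then undergoes a Carroll-type [3,3] shift through the array C2=C(OH)–O–C17–C15=C1 that forms C1–C2, moves the double bond to C15=C17 and releases the carboxyl group, lost as CO2 from 21. The closest known reactions are acylketene macrolactonization, the intermolecular Carroll rearrangement of allyl acetoacetates and Claisen ring contractions of macrolactones to carbocycles; a stepwise path (six-membered conjugate addition of the enol to C1, then β-elimination of the carboxylate) would lead to the same product. The 18-membered ring closes by O-acylation at the ketene carbon, and the 14-membered carbocycle closes by ring contraction, C2 adding to C1 of the butenolide alkene in a chair-like six-membered transition state. C1 is the only new stereocenter and is controlled by C14: C2 should be delivered to the butenolide face anti to the C13-bearing substituent, which gives the trans-fused lactone (1R). The step needs regioselectivity for C1 over C17, which the sigmatropic topology enforces; chemoselectivity for the C17 hydroxyl, secured because O13 is acetylated and O4 is silylated; and suppression of oligomers, secured by high dilution. The C7=C8 alkene cannot interfere because no radical or cation is generated at C2 or C3.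

**Step 15**
Reactants: 22 (the macrocyclic 3-ketone of step 14)
Product: 23 (1R,3S,4R,7E,11E,13S,14R)-13-acetoxy-3-hydroxy-4-(tert-butyldimethylsilyloxy)cembra-7,11,15(17)-trien-16,14-olide
Conditions: (R)-2-methyl-CBS-oxazaborolidine [(R)-1-methyl-3,3-diphenyltetrahydro-1H,3H-pyrrolo[1,2-c][1,3,2]oxazaborole] (1 equiv), catecholborane, toluene, −40 °C
Reagents that add atoms: none
Why: Corey–Bakshi–Shibata reduction under reagent control should place hydride on the face that gives the 3S-alcohol, with the quaternary silyloxy-bearing C4 as the large group and the C2 methylene as the small group; catecholborane spares the lactone, the acetate and the alkenes.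

**Step 16**
Reactants: 23 (the 3S-alcohol of step 15)
Product: 24 (1R,3S,4R,7E,11E,13S,14R)-13-acetoxy-3,4-dihydroxycembra-7,11,15(17)-trien-16,14-olide
Conditions: aqueous HF, MeCN, 0 °C → rt
Reagents that add atoms: none
Why: acidic fluoride desilylation removes the tertiary silyl ether without base, so neither acetate migration nor conjugate addition to the α-methylene lactone is expected.

**Step 17**
Reactants: 24 (the 3,4-diol of step 16)
Product: 25 Crassocolide B
Conditions: Ac2O, pyridine, 4-(dimethylamino)pyridine (cat.), CH2Cl2, 0 °C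
Reagents that add atoms: acetic anhydride CC(=O)OC(C)=O
Why: acylation is selective for the secondary C3 hydroxyl because the tertiary C4 hydroxyl does not react at 0 °C.

**Compound list**

1 | (2E,6E)-farnesol | OC/C=C(\C)CC/C=C(\C)CCC=C(C)C | starting material
2 | (2R,3R,6E)-2,3-epoxy-3,7,11-trimethyldodeca-6,10-dien-1-ol | OC[C@H]1O[C@]1(C)CC/C=C(\C)CCC=C(C)C | intermediate
3 | (2S,3R,6E)-1-chloro-2,3-epoxy-3,7,11-trimethyldodeca-6,10-diene | ClC[C@H]1O[C@]1(C)CC/C=C(\C)CCC=C(C)C | intermediate
4 | (3R,6E)-3,7,11-trimethyldodeca-6,10-dien-1-yn-3-ol | C#C[C@](C)(O)CC/C=C(\C)CCC=C(C)C | intermediate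
5 | (3R,6E)-3-(tert-butyldimethylsilyloxy)-3,7,11-trimethyldodeca-6,10-dien-1-yne | C#C[C@](C)(O[Si](C)(C)C(C)(C)C)CC/C=C(\C)CCC=C(C)C | intermediate
6 | tert-butyl (4R,7E)-4-(tert-butyldimethylsilyloxy)-4,8,12-trimethyltrideca-7,11-dien-2-ynoate | CC(C)(C)OC(=O)C#C[C@](C)(O[Si](C)(C)C(C)(C)C)CC/C=C(\C)CCC=C(C)C | intermediate
7 | tert-butyl (4R,7E,11E)-4-(tert-butyldimethylsilyloxy)-13-hydroxy-4,8,12-trimethyltrideca-7,11-dien-2-ynoate | CC(C)(C)OC(=O)C#C[C@](C)(O[Si](C)(C)C(C)(C)C)CC/C=C(\C)CC/C=C(\C)CO | intermediate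
8 | tert-butyl (4R,7E,11E)-4-(tert-butyldimethylsilyloxy)-13-hydroxy-4,8,12-trimethyl-3-(pyrrolidin-1-yl)trideca-2,7,11-trienoate (enamino ester, C2=C3 geometry not defined) | CC(C)(C)OC(=O)C=C(N1CCCC1)[C@](C)(O[Si](C)(C)C(C)(C)C)CC/C=C(\C)CC/C=C(\C)CO | intermediate
9 | tert-butyl (4R,7E,11E)-4-(tert-butyldimethylsilyloxy)-13-hydroxy-4,8,12-trimethyl-3-oxotrideca-7,11-dienoate | CC(C)(C)OC(=O)CC(=O)[C@](C)(O[Si](C)(C)C(C)(C)C)CC/C=C(\C)CC/C=C(\C)CO | intermediate
10 | tert-butyl (4R,7E,11E)-4-(tert-butyldimethylsilyloxy)-4,8,12-trimethyl-3,13-dioxotrideca-7,11-dienoate | CC(C)(C)OC(=O)CC(=O)[C@](C)(O[Si](C)(C)C(C)(C)C)CC/C=C(\C)CC/C=C(\C)C=O | intermediate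
11 | 3-furanmethanol | OCc1ccoc1 | starting material
12 | dimethyl [3-(hydroxymethyl)furan-2-yl]boronate (present as its lithium alkoxide) | COB(OC)c1occc1CO | intermediate
13 | 3-(hydroxymethyl)furan-2(5H)-one | O=C1OCC=C1CO | intermediate
14 | 3-[(tert-butyldimethylsilyloxy)methyl]furan-2(5H)-one | O=C1OCC=C1CO[Si](C)(C)C(C)(C)C | intermediate
15 | 2-(trimethylsilyloxy)-3-[(tert-butyldimethylsilyloxy)methyl]furan | C[Si](C)(C)Oc1occc1CO[Si](C)(C)C(C)(C)C | intermediate
16 | tert-butyl (4R,7E,11E,13S)-4-(tert-butyldimethylsilyloxy)-13-hydroxy-13-[(2R)-4-[(tert-butyldimethylsilyloxy)methyl]-5-oxo-2,5-dihydrofuran-2-yl]-4,8,12-trimethyl-3-oxotrideca-7,11-dienoate | CC(C)(C)OC(=O)CC(=O)[C@](C)(O[Si](C)(C)C(C)(C)C)CC/C=C(\C)CC/C=C(\C)[C@H](O)[C@@H]1OC(=O)C(CO[Si](C)(C)C(C)(C)C)=C1 | intermediate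
17 | C13 acetate of 16 | CC(C)(C)OC(=O)CC(=O)[C@](C)(O[Si](C)(C)C(C)(C)C)CC/C=C(\C)CC/C=C(\C)[C@H](OC(C)=O)[C@@H]1OC(=O)C(CO[Si](C)(C)C(C)(C)C)=C1 | intermediate
18 | tert-butyl (4R,7E,11E,13S)-13-acetoxy-4-(tert-butyldimethylsilyloxy)-13-[(2R)-4-(hydroxymethyl)-5-oxo-2,5-dihydrofuran-2-yl]-4,8,12-trimethyl-3-oxotrideca-7,11-dienoate | CC(C)(C)OC(=O)CC(=O)[C@](C)(O[Si](C)(C)C(C)(C)C)CC/C=C(\C)CC/C=C(\C)[C@H](OC(C)=O)[C@@H]1OC(=O)C(CO)=C1 | intermediate
19 | acylketene from 18 by loss of tert-butanol (O=C=CH–C3(=O)–) | O=C=CC(=O)[C@](C)(O[Si](C)(C)C(C)(C)C)CC/C=C(\C)CC/C=C(\C)[C@H](OC(C)=O)[C@@H]1OC(=O)C(CO)=C1 | intermediate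
20 | 18-membered allyl β-keto lactone (ester between O17 and the ketene carbon of 19) | O=C1CC(=O)[C@](C)(O[Si](C)(C)C(C)(C)C)CC/C=C(\C)CC/C=C(\C)[C@H](OC(C)=O)[C@@H]2OC(=O)C(CO1)=C2 | intermediate
21 | 2-carboxy derivative of 22 (β-keto acid, C2 configuration not defined) | C=C1C(=O)O[C@@H]2[C@@H]1C(C(=O)O)C(=O)[C@](C)(O[Si](C)(C)C(C)(C)C)CC/C=C(\C)CC/C=C(\C)[C@@H]2OC(C)=O | intermediate
22 | (1R,4R,7E,11E,13S,14R)-13-acetoxy-4-(tert-butyldimethylsilyloxy)-3-oxocembra-7,11,15(17)-trien-16,14-olide | C=C1C(=O)O[C@@H]2[C@@H]1CC(=O)[C@](C)(O[Si](C)(C)C(C)(C)C)CC/C=C(\C)CC/C=C(\C)[C@@H]2OC(C)=O | intermediate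
23 | (1R,3S,4R,7E,11E,13S,14R)-13-acetoxy-3-hydroxy-4-(tert-butyldimethylsilyloxy)cembra-7,11,15(17)-trien-16,14-olide | C=C1C(=O)O[C@@H]2[C@@H]1C[C@H](O)[C@](C)(O[Si](C)(C)C(C)(C)C)CC/C=C(\C)CC/C=C(\C)[C@@H]2OC(C)=O | intermediate
24 | (1R,3S,4R,7E,11E,13S,14R)-13-acetoxy-3,4-dihydroxycembra-7,11,15(17)-trien-16,14-olide | C=C1C(=O)O[C@@H]2[C@@H]1C[C@H](O)[C@](C)(O)CC/C=C(\C)CC/C=C(\C)[C@@H]2OC(C)=O | intermediate
25 | Crassocolide B, (1R,3S,4R,7E,11E,13S,14R)-3,13-diacetoxy-4-hydroxycembra-7,11,15(17)-trien-16,14-olide | C=C1C(=O)O[C@@H]2[C@@H]1C[C@H](OC(C)=O)[C@](C)(O)CC/C=C(\C)CC/C=C(\C)[C@@H]2OC(C)=O | target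

**Step count and risks**

Total: 17 steps. Longest linear sequence: 15 steps (steps 1–8 and 11–17, from farnesol); steps 9–10 make the furan partner.

Steps most likely to fail:

1. Step 14 (Proposed new method). Possible failure: intermolecular acylketene trapping leading to oligomers, or a macrolactone 20 that resists the sigmatropic shift and degrades on prolonged heating. Fallback with known reaction types: from 18, acetylation of the C17 hydroxyl (Ac2O, pyridine) gives the allylic acetate F1. Treatment of F1 with Cs2CO3 and catalytic 1,4-diazabicyclo[2.2.2]octane in MeCN at high dilution should let the soft β-keto ester enolate close the 14-membered ring by conjugate addition to C1 and β-elimination of acetate (SN2′ alkylation of a Morita–Baylis–Hillman-type acetate, combined with a standard carbonate-mediated β-keto ester macrocyclization), giving the ring-bound tert-butyl β-keto ester F2. Cleavage of the tert-butyl ester with CF3CO2H in CH2Cl2 at 0 °C and warming in toluene takes F2 through β-keto acid 21, and the route is rejoined at 22.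

2. Step 11. Possible failure: poor anti/syn facial selectivity, or inhibition of the Lewis acid through chelation by the β-keto ester. Fallback: from 7, pyrrolidine is added and enamino ester 8 is isolated without hydrolysis, then oxidized with MnO2 to the enamino ester enal F3. F3 and 15 are combined under Lewis-base catalysis (N-benzylcinchoninium or N-benzylcinchonidinium phenoxide, the pseudoenantiomer giving the 13S-alcohol being chosen by trial; THF, −78 °C), a vinylogous Mukaiyama aldol manifold that favours the anti adduct and tolerates the non-acidic masked keto ester, to give the anti aldol adduct F4. Acetylation gives its C13 acetate F5, and enamine hydrolysis with aqueous oxalic acid in THF rejoins the route at 17.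

3. Step 15. Possible failure: slow or poorly face-selective hydride delivery to the hindered ketone between C2 and the quaternary C4. Fallback: from 22, the tertiary silyl ether is removed first (aqueous HF, MeCN) to give the α-hydroxy ketone F6. Reduction with Zn(BH4)2 in Et2O at −20 °C under chelation control (zinc bridging the C3 carbonyl and the C4 hydroxyl, hydride entering from the side of the C4 methyl group, which is smaller than the ring chain at C5) should give the anti 3,4-diol, and the route is rejoined at 24.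

**Further compounds**

F1 | step 14 | tert-butyl (4R,7E,11E,13S)-13-acetoxy-13-[(2R)-4-(acetoxymethyl)-5-oxo-2,5-dihydrofuran-2-yl]-4-(tert-butyldimethylsilyloxy)-4,8,12-trimethyl-3-oxotrideca-7,11-dienoate | CC(C)(C)OC(=O)CC(=O)[C@](C)(O[Si](C)(C)C(C)(C)C)CC/C=C(\C)CC/C=C(\C)[C@H](OC(C)=O)[C@@H]1OC(=O)C(COC(C)=O)=C1
F2 | step 14 | tert-butyl ester of 21 (2-tert-butoxycarbonyl derivative of 22, C2 configuration not defined) | C=C1C(=O)O[C@@H]2[C@@H]1C(C(=O)OC(C)(C)C)C(=O)[C@](C)(O[Si](C)(C)C(C)(C)C)CC/C=C(\C)CC/C=C(\C)[C@@H]2OC(C)=O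
F3 | step 11 | tert-butyl (4R,7E,11E)-4-(tert-butyldimethylsilyloxy)-4,8,12-trimethyl-13-oxo-3-(pyrrolidin-1-yl)trideca-2,7,11-trienoate | CC(C)(C)OC(=O)C=C(N1CCCC1)[C@](C)(O[Si](C)(C)C(C)(C)C)CC/C=C(\C)CC/C=C(\C)C=O
F4 | step 11 | 3-(pyrrolidin-1-yl)-2-ene (enamino ester) analogue of 16 | CC(C)(C)OC(=O)C=C(N1CCCC1)[C@](C)(O[Si](C)(C)C(C)(C)C)CC/C=C(\C)CC/C=C(\C)[C@H](O)[C@@H]1OC(=O)C(CO[Si](C)(C)C(C)(C)C)=C1
F5 | step 11 | 3-(pyrrolidin-1-yl)-2-ene (enamino ester) analogue of 17 | CC(C)(C)OC(=O)C=C(N1CCCC1)[C@](C)(O[Si](C)(C)C(C)(C)C)CC/C=C(\C)CC/C=C(\C)[C@H](OC(C)=O)[C@@H]1OC(=O)C(CO[Si](C)(C)C(C)(C)C)=C1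
F6 | step 15 | (1R,4R,7E,11E,13S,14R)-13-acetoxy-4-hydroxy-3-oxocembra-7,11,15(17)-trien-16,14-olide | C=C1C(=O)O[C@@H]2[C@@H]1CC(=O)[C@](C)(O)CC/C=C(\C)CC/C=C(\C)[C@@H]2OC(C)=O
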